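A small charge of single-handed free catalyst, 7.6 mol% in the north-east run, gave 83.8% left-handed product after 90.0 s, and you want to know what 5.1 mol% gives in the flask, a charge smaller than that.

all flasks: left-handed substrate 0.40 M; right-handed substrate 0.40 M; racemization catalyst 5 mol%
- north-east: coupling partner 4 equiv; free catalyst 7.6 mol%; run made earlier
- flask: coupling partner 4.00 equiv; free catalyst 5.1 mol%; time 5.0 min

north-east run (percent of the left-handed substrate and right-handed substrate together charged)

| time / s | left-handed product / % | right-handed product / % |
|---|---|---|
| 10.0 | 48.9 | 5.9 |
| 15.0 | 57.6 | 4.8 |
| 40.0 | 75.1 | 7.9 |
| 90.0 | 83.8 | 8.0 |

(scatter of a reading: 0.5 percentage points)

- free catalyst is single-handed; left-handed substrate and right-handed substrate are mirror images of each other, charged as a racemate, each of them at the stated concentration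
- an excess is the difference of the two amounts in percent of their sum
- an excess is below zero if the other one leads
- no earlier run changes the charge of free catalyst; that part of a forecast is a guess

- left-handed product and right-handed product together, in percent of the left-handed substrate and right-handed substrate charged together, at 5.0 min
- excess of left-handed product over right-handed product in the product at 5.0 min
- whether the exchange between left-handed substrate and right-handed substrate keeps pace with the reaction: how far the product's excess at 5.0 min gets from its value without exchange to its value with instant exchange (above 80% keeps pace, below 20% hardly takes part, else lags behind)

Keep a ledger of the substrates, the limiting reagent on paper, in percent of the charge. Left-handed substrate was half of the north-east charge, yet left-handed product reads 83.8%, so at least 33.8% of the charge crossed over from right-handed substrate. Right-handed product reads 7.9% at 40.0 s and 8.0% at 90.0 s, each good to 0.5 percentage points, so these readings show no late surge.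

Add the four readings of each product and divide: you get 9.98 of left-handed product for each part of right-handed product. This ratio of the amounts made is the split, or selectivity factor.

Suppose both couplings use the same [free catalyst] and [coupling partner], and exchange holds [left-handed substrate] equal to [right-handed substrate]. Those factors then cancel from the ratio of the two rates, which is constant, and integrating it in closed form gives [left-handed product]/[right-handed product] equal to the split at every time. So the smaller charge of free catalyst leaves the split unchanged, whatever amount reacts. Of each portion that reacts, 90.9% becomes left-handed product, and the excess is 81.8%.

The forecast says 95.5% (91% to 98%), an excess of 82.5% (79.5% to 85.5%), and keeps pace, holding that “exchange appears to keep up with the coupling”. My excess is a little lower than its figure but inside its range. The amount reacted is a guess for me too, so I take its 95.5% and close the books: 86.8% left-handed product, 8.69% right-handed product, 4.50% substrate left.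

The flask gives 92.4% and an excess of 81.7%, and the exchange keeps pace, getting 99.7% of the way to instant exchange.

    coupling partner + free catalyst + left-handed substrate → free catalyst + left-handed product (k = 4.10 /M²/s)
    coupling partner + free catalyst + right-handed substrate → free catalyst + right-handed product (k = 0.410 /M²/s)
    left-handed substrate + racemization catalyst ⇌ right-handed substrate + racemization catalyst, rate k3*[racemization catalyst]*[left-handed substrate] forward; the back reaction follows from the equilibrium constant (k = 320 /M/s)
    2 coupling partner → self-condensation product (k = 0.0150 /M/s)
    racemization catalyst ⇌ dormant form (K = 0.920, k = 0.150 /s)

Among the substrate left in the flask at 5.00 min, right-handed substrate leads by 0.0245%. The split puts 84.0% of the flask's charge in left-handed product, and the flask holds 84.0%. In the neighbour charged with 3.1 mol% of free catalyst, 80.6% ends as product, which the split makes 73.3% left-handed product, against 73.2% in that neighbour.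

The numbers in the tables were generated by integration for substances that don't exist; noise was put on by code.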